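The lactone ring is taken apart at the C4–C5 bond. C5, the ring OCH2 carbon, hangs on the C4 stereocentre, which sits β to the carbonyl carbon C2, so C5 can be delivered as the carbon of nitromethane to the β-position of an enal whose CHO carbon ends up as C2. One amine-catalysed conjugate addition therefore forms C4–C5 and fixes C4 as R; no ring is closed. Its precursor is the linear (E)-4-arylbut-2-enal carrying the 3,4-dimethoxyphenyl group. The nitro carbon is later taken to the CH2O level, the ring is closed, and the aryl carbinol is attached at C3 by acylation and chelation-controlled reduction.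

Key step: step 2

Remark: atoms are numbered as in the lactone (O1, C2 = carbonyl carbon, C3, C4, C5 = OCH2) and the carbinol carbon is called C7; the target is read from its SMILES as the 3,4-trans lactone (3S,4R) with an S carbinol.

Step 1
Reactants: 1 methyl eugenol; 2 (E)-crotonaldehyde
Product: 3 (E)-4-(3,4-dimethoxyphenyl)but-2-enal
Conditions: second-generation Hoveyda–Grubbs catalyst (3 mol%), 1,4-benzoquinone (10 mol%), 2 (5 equiv), CH2Cl2, 40 °C
Reagents that add atoms: none
Why: Olefin cross-metathesis between a terminal allylarene and an electron-poor enal that is slow to homodimerise should favour the cross product and, being reversible, give the more stable E enal with loss of propene, while benzoquinone suppresses ruthenium hydride-mediated migration of the allyl double bond.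

Step 2
Reactants: 3 (E)-4-(3,4-dimethoxyphenyl)but-2-enal; 4 nitromethane
Product: 5 (R)-3-(3,4-dimethoxybenzyl)-4-nitrobutanal
Conditions: (S)-2-[diphenyl(trimethylsilyloxy)methyl]pyrrolidine (10 mol%), PhCO2H (20 mol%), 4 (5 equiv), MeOH, 0 °C to rt
Reagents that add atoms: none
Why: Condensation of the secondary amine with enal 3 gives an E-configured α,β-unsaturated iminium ion, to whose β-carbon the nitronate (formed from 4 by benzoate) adds; the resulting enamine is protonated and hydrolysed, which frees aldehyde 5 and the catalyst. The closest known reaction type is the diarylprolinol silyl ether-catalysed iminium Michael addition of nitroalkanes to β-substituted enals. No ring is closed; only the C4–C5 bond (lactone numbering) is made. The new stereocentre is set by the catalyst: the diphenyl(trimethylsilyloxy)methyl group of the S catalyst covers one face of the s-trans iminium ion, so the nitronate should attack the Re face of the β-carbon and give C4 as R (the R catalyst would give the enantiomer). The step needs 1,4- over 1,2-addition and β-attack without γ-deprotonation: iminium activation favours conjugate addition over a Henry reaction, while the acid co-catalyst, the low temperature and the excess of nitromethane should keep the iminium ion from draining into the arene-conjugated dienamine through its benzylic γ-hydrogens.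

Step 3
Reactants: 5 (R)-3-(3,4-dimethoxybenzyl)-4-nitrobutanal
Product: 6 (R)-3-(3,4-dimethoxybenzyl)-4-nitrobutanoic acid
Conditions: NaClO2, NaH2PO4, 2-methyl-2-butene, t-BuOH/H2O, 0 °C to rt
Reagents that add atoms: sodium chlorite, [Na+].[O-]Cl=O
Why: Pinnick oxidation converts the aldehyde into the acid under weakly acidic conditions, so no nitronate forms and the stereocentre is untouched, while 2-methyl-2-butene traps HOCl before it can chlorinate the electron-rich arene.

Step 4
Reactants: 6 (R)-3-(3,4-dimethoxybenzyl)-4-nitrobutanoic acid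
Product: 7 methyl (R)-3-(3,4-dimethoxybenzyl)-4-nitrobutanoate
Conditions: MeOH, H2SO4 (cat.), 50 °C
Reagents that add atoms: methanol, CO
Why: Fischer esterification masks the future C2 carboxyl as its methyl ester so that it can be told apart from the acid generated next at C5; the primary nitroalkane, the aryl ethers and the non-acidic stereocentre are inert to acid in methanol.

Step 5
Reactants: 7 methyl (R)-3-(3,4-dimethoxybenzyl)-4-nitrobutanoate
Product: 8 (R)-2-(3,4-dimethoxybenzyl)-4-methoxy-4-oxobutanoic acid
Conditions: NaNO2 (3 equiv), AcOH (10 equiv), DMSO, 35 °C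
Reagents that add atoms: sodium nitrite, [Na+].[O-]N=O; water, O
Why: Nitrite-mediated oxidation of a primary nitroalkane to the carboxylic acid (nitrosation to the nitrolic acid, loss of nitrite to the nitrile oxide, then hydration and denitrosative hydrolysis) runs in weakly acidic medium, which should leave the adjacent stereocentre and the methyl ester intact and avoids the epimerisable α-chiral aldehyde of a Nef reaction.

Step 6
Reactants: 8 (R)-2-(3,4-dimethoxybenzyl)-4-methoxy-4-oxobutanoic acid
Product: 10 (R)-4-(3,4-dimethoxybenzyl)dihydrofuran-2(3H)-one, via hydroxy ester 9 (not isolated)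
Conditions: BH3·SMe2, THF, 0 °C to rt; MeOH quench; then TsOH·H2O (cat.), CH2Cl2, rt
Reagents that add atoms: none
Why: Chemoselective borane reduction of the free carboxylic acid in the presence of the methyl ester gives γ-hydroxy ester 9, which closes under acid catalysis by 5-exo-trig lactonisation with loss of methanol; the C4 centre is not involved and stays R.

Step 7
Reactants: 11 methyl vanillate
Product: 12 methyl 3-methoxy-4-(triisopropylsilyloxy)benzoate
Conditions: TIPSCl, imidazole, DMF, rt
Reagents that add atoms: triisopropylsilyl chloride, CC(C)[Si](Cl)(C(C)C)C(C)C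
Why: Imidazole-promoted silylation of the phenol gives a bulky aryl silyl ether that should survive the amide base and the methoxide released in the Claisen step and can later be removed by fluoride under near-neutral conditions.

Step 8
Reactants: 10 (R)-4-(3,4-dimethoxybenzyl)dihydrofuran-2(3H)-one; 12 methyl 3-methoxy-4-(triisopropylsilyloxy)benzoate
Product: 13 (3S,4R)-4-(3,4-dimethoxybenzyl)-3-[3-methoxy-4-(triisopropylsilyloxy)benzoyl]dihydrofuran-2(3H)-one
Conditions: LiHMDS (2.5 equiv), 12 (1.3 equiv), THF, −78 °C to 0 °C; AcOH quench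
Reagents that add atoms: none
Why: In this crossed Claisen condensation the lithium enolate of lactone 10 adds to the non-enolisable benzoate 12 and the equilibrium is pulled over by deprotonation of the β-keto lactone by the second equivalent of base; on protonation the doubly activated C3 should settle in the more stable 3,4-trans arrangement (3S) next to the fixed C4 centre.

Step 9
Reactants: 13 (3S,4R)-4-(3,4-dimethoxybenzyl)-3-[3-methoxy-4-(triisopropylsilyloxy)benzoyl]dihydrofuran-2(3H)-one
Product: 14 (3S,4R)-4-(3,4-dimethoxybenzyl)-3-{(S)-hydroxy[3-methoxy-4-(triisopropylsilyloxy)phenyl]methyl}dihydrofuran-2(3H)-one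
Conditions: Zn(BH4)2, Et2O/CH2Cl2, −78 °C to −20 °C; aq. NH4Cl
Reagents that add atoms: none
Why: In this chelation-controlled reduction of an α-substituted β-keto ester, divalent zinc ties the ketone and lactone carbonyl oxygens into a six-membered chelate and hydride adds to the ketone face on the side of the C3 hydrogen, away from ring carbon C4, which should give the syn (erythro) alcohol, that is the S carbinol next to 3S, while the lactone is not reduced at this temperature.

Step 10
Reactants: 14 (3S,4R)-4-(3,4-dimethoxybenzyl)-3-{(S)-hydroxy[3-methoxy-4-(triisopropylsilyloxy)phenyl]methyl}dihydrofuran-2(3H)-one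
Product: 15 (3S,4R)-4-(3,4-dimethoxybenzyl)-3-[(S)-hydroxy(4-hydroxy-3-methoxyphenyl)methyl]dihydrofuran-2(3H)-one
Conditions: TBAF, AcOH (1 equiv each), THF, 0 °C
Reagents that add atoms: none
Why: Fluoride-induced desilylation of the aryl silyl ether, buffered with acetic acid so that the medium is neither basic enough for retro-aldol cleavage or C3 epimerisation of the β-hydroxy lactone nor acidic enough to ionise the electron-rich benzylic alcohol.

Compound list
1 | methyl eugenol (4-allyl-1,2-dimethoxybenzene) | C=CCc1ccc(OC)c(OC)c1 | starting material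
2 | (E)-crotonaldehyde | C/C=C/C=O | starting material
3 | (E)-4-(3,4-dimethoxyphenyl)but-2-enal | O=C/C=C/Cc1ccc(OC)c(OC)c1 | intermediate
4 | nitromethane | C[N+](=O)[O-] | starting material
5 | (R)-3-(3,4-dimethoxybenzyl)-4-nitrobutanal | O=CC[C@H](C[N+](=O)[O-])Cc1ccc(OC)c(OC)c1 | intermediate
6 | (R)-3-(3,4-dimethoxybenzyl)-4-nitrobutanoic acid | OC(=O)C[C@H](C[N+](=O)[O-])Cc1ccc(OC)c(OC)c1 | intermediate
7 | methyl (R)-3-(3,4-dimethoxybenzyl)-4-nitrobutanoate | COC(=O)C[C@H](C[N+](=O)[O-])Cc1ccc(OC)c(OC)c1 | intermediate
8 | (R)-2-(3,4-dimethoxybenzyl)-4-methoxy-4-oxobutanoic acid | COC(=O)C[C@H](C(=O)O)Cc1ccc(OC)c(OC)c1 | intermediate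
9 | methyl (R)-3-(3,4-dimethoxybenzyl)-4-hydroxybutanoate (hydroxy ester, formed in the flask in step 6) | COC(=O)C[C@H](CO)Cc1ccc(OC)c(OC)c1 | intermediate
10 | (R)-4-(3,4-dimethoxybenzyl)dihydrofuran-2(3H)-one | O=C1OC[C@H](Cc2ccc(OC)c(OC)c2)C1 | intermediate
11 | methyl vanillate (methyl 4-hydroxy-3-methoxybenzoate) | COC(=O)c1ccc(O)c(OC)c1 | starting material
12 | methyl 3-methoxy-4-(triisopropylsilyloxy)benzoate | COC(=O)c1ccc(O[Si](C(C)C)(C(C)C)C(C)C)c(OC)c1 | intermediate
13 | (3S,4R)-4-(3,4-dimethoxybenzyl)-3-[3-methoxy-4-(triisopropylsilyloxy)benzoyl]dihydrofuran-2(3H)-one | COc1cc(C(=O)[C@H]2C(=O)OC[C@@H]2Cc2ccc(OC)c(OC)c2)ccc1O[Si](C(C)C)(C(C)C)C(C)C | intermediate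
14 | (3S,4R)-4-(3,4-dimethoxybenzyl)-3-{(S)-hydroxy[3-methoxy-4-(triisopropylsilyloxy)phenyl]methyl}dihydrofuran-2(3H)-one | COc1cc([C@@H](O)[C@H]2C(=O)OC[C@@H]2Cc2ccc(OC)c(OC)c2)ccc1O[Si](C(C)C)(C(C)C)C(C)C | intermediate
15 | (3S,4R)-4-(3,4-dimethoxybenzyl)-3-[(S)-hydroxy(4-hydroxy-3-methoxyphenyl)methyl]dihydrofuran-2(3H)-one | COc1cc([C@@H](O)[C@H]2C(=O)OC[C@@H]2Cc2ccc(OC)c(OC)c2)ccc1O | target

Total step count: 10 steps.
Longest linear sequence: 9 steps (steps 1–6, 8, 9, 10, from methyl eugenol 1); step 7 is a one-step side branch.

Steps most likely to fail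

Step 2. The iminium ion may lose a benzylic γ-proton and drain into the arene-conjugated dienamine (double-bond migration, self-condensation), or facial control may be insufficient. The fallback sets out from methyl eugenol 1 and comes back at lactone 10, and sets the C4 centre by auxiliary-controlled enolate alkylation instead of conjugate addition. Hydroboration–oxidation of 1 (9-BBN, THF; NaOH, H2O2) should give 3-(3,4-dimethoxyphenyl)propan-1-ol F1, which is oxidised (TEMPO, PhI(OAc)2, MeCN/H2O) to 3-(3,4-dimethoxyphenyl)propanoic acid F2. Activation as the pivaloyl mixed anhydride (PivCl, Et3N) and N-acylation of (S)-4-benzyl-2-oxazolidinone (LiCl, THF) gives (S)-4-benzyl-3-[3-(3,4-dimethoxyphenyl)propanoyl]oxazolidin-2-one F3. Its sodium Z-enolate (NaHMDS, THF, −78 °C) is alkylated with tert-butyl bromoacetate on the face away from the auxiliary benzyl group, giving tert-butyl (R)-3-{[(S)-4-benzyl-2-oxooxazolidin-3-yl]carbonyl}-4-(3,4-dimethoxyphenyl)butanoate F4. LiOH/H2O2 removes the auxiliary to give (R)-4-tert-butoxy-2-(3,4-dimethoxybenzyl)-4-oxobutanoic acid F5. BH3·SMe2 reduces the acid to tert-butyl (R)-3-(3,4-dimethoxybenzyl)-4-hydroxybutanoate F6, and CF3CO2H in CH2Cl2 closes it to 10.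

Step 8. Acyl transfer to the electron-rich, deactivated benzoate may be slow, so that the lactone enolate decomposes or self-condenses, or methoxide may strip the silyl group. The fallback sets out from lactone 10 and comes back at keto lactone 13, and replaces the ester by the far more electrophilic aldehyde. Commercial vanillin is silylated (TIPSCl, imidazole, DMF) to 3-methoxy-4-(triisopropylsilyloxy)benzaldehyde F7. The lithium enolate of 10 (LiHMDS, THF, −78 °C) adds to it in an aldol reaction to give the 3,4-trans adduct (3S,4R)-4-(3,4-dimethoxybenzyl)-3-{hydroxy[3-methoxy-4-(triisopropylsilyloxy)phenyl]methyl}dihydrofuran-2(3H)-one F8 as a mixture of carbinol epimers. Oxidation of the mixture with Dess–Martin periodinane (NaHCO3, CH2Cl2) converges on 13.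

Step 9. Facial selectivity at the ketone may be poor if the zinc chelate is not the reacting species, so that the carbinol epimer forms. The fallback sets out from keto lactone 13 and comes back at alcohol 14, and moves from substrate control to catalyst control. Asymmetric transfer hydrogenation with RuCl(p-cymene)[(S,S)-TsDPEN] in HCO2H/Et3N should set the S carbinol through the catalyst's recognition of the aryl ketone, while C3 stays labile and settles trans to C4. This fallback makes no new compound (F0).

Further compounds
F1 | step 2 | 3-(3,4-dimethoxyphenyl)propan-1-ol | OCCCc1ccc(OC)c(OC)c1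
F2 | step 2 | 3-(3,4-dimethoxyphenyl)propanoic acid | OC(=O)CCc1ccc(OC)c(OC)c1
F3 | step 2 | (S)-4-benzyl-3-[3-(3,4-dimethoxyphenyl)propanoyl]oxazolidin-2-one | O=C(CCc1ccc(OC)c(OC)c1)N1C(=O)OC[C@@H]1Cc1ccccc1
F4 | step 2 | tert-butyl (R)-3-{[(S)-4-benzyl-2-oxooxazolidin-3-yl]carbonyl}-4-(3,4-dimethoxyphenyl)butanoate | CC(C)(C)OC(=O)C[C@@H](Cc1ccc(OC)c(OC)c1)C(=O)N1C(=O)OC[C@@H]1Cc1ccccc1
F5 | step 2 | (R)-4-tert-butoxy-2-(3,4-dimethoxybenzyl)-4-oxobutanoic acid | CC(C)(C)OC(=O)C[C@H](C(=O)O)Cc1ccc(OC)c(OC)c1
F6 | step 2 | tert-butyl (R)-3-(3,4-dimethoxybenzyl)-4-hydroxybutanoate | CC(C)(C)OC(=O)C[C@H](CO)Cc1ccc(OC)c(OC)c1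
F7 | step 8 | 3-methoxy-4-(triisopropylsilyloxy)benzaldehyde | COc1cc(C=O)ccc1O[Si](C(C)C)(C(C)C)C(C)C
F8 | step 8 | (3S,4R)-4-(3,4-dimethoxybenzyl)-3-{hydroxy[3-methoxy-4-(triisopropylsilyloxy)phenyl]methyl}dihydrofuran-2(3H)-one (carbinol epimers) | COc1cc(C(O)[C@H]2C(=O)OC[C@@H]2Cc2ccc(OC)c(OC)c2)ccc1O[Si](C(C)C)(C(C)C)C(C)C
F0 | step 9 | none | none
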